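The route rests on making the para-phenylene ring B last. Ring B carries only the ether oxygen to ring C at C4 and the bridge CH2 to ring A at C1. This is exactly the 1,4-pattern that a 2-oxygenated butadiene and a terminal alkyne deliver. A cobalt(I)–dppe-catalysed intramolecular [4+2] of open-chain 18 forms two C–C bonds, ring B (as a 1,4-cyclohexadiene) and the 18-membered macrocycle in one operation. Precursor 18 holds rings A–O–D–CH2CH2–C preassembled, a buta-1,3-dien-2-yl ether on the ring C oxygen and a but-3-ynyl chain on ring A. The alkyne is carried through the titanium methylenation as its gem-dibromoalkene; DDQ and BBr3 finish.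

Key step: step 11

Ring labels: A = hydroquinone-type ring, B = para-phenylene, C = catechol-type ring, D = meta-phenylene. The ring sequence is A–CH2CH2–B–O–C–CH2CH2–D–O–A.

Remark on stereochemistry: the target SMILES contains no stereocentre, no stereogenic double bond and no atropisomer descriptor. The 18-membered cyclophane is taken as conformationally mobile and achiral, so no step has to set or preserve configuration.

Step 1
Reactants: 1 3-hydroxybenzyl alcohol
Product: 2 (3-hydroxybenzyl)triphenylphosphonium bromide
Conditions: PPh3·HBr (1.05 equiv), MeCN, reflux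
Reagents that add atoms: triphenylphosphine hydrobromide, Br.c1ccc(cc1)P(c1ccccc1)c1ccccc1
Why: Benzylic alcohols are converted directly into benzylphosphonium bromides by PPh3·HBr (acid-promoted substitution at the benzylic carbon), and the free ring D phenol is inert, so no protecting group is needed.

Step 2
Reactants: 2 (3-hydroxybenzyl)triphenylphosphonium bromide; 3 3-(benzyloxy)-4-methoxybenzaldehyde (O-benzylisovanillin)
Product: 5 3-{2-[3-(benzyloxy)-4-methoxyphenyl]ethenyl}phenol (E/Z mixture), via potassium 3-[(triphenyl-λ5-phosphanylidene)methyl]phenolate 4 (not isolated)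
Conditions: KOtBu (2.2 equiv), THF, 0 °C; then 3, 0 °C → rt; 1 M HCl quench
Reagents that add atoms: none
Why: Wittig olefination with a semistabilised benzylic ylide, in which the second equivalent of base only parks the ring D phenol as its phenolate and the E/Z mixture is irrelevant because the alkene is saturated in step 5.

Step 3
Reactants: 5 3-{2-[3-(benzyloxy)-4-methoxyphenyl]ethenyl}phenol; 6 2-fluoro-5-methoxybenzaldehyde
Product: 7 2-(3-{2-[3-(benzyloxy)-4-methoxyphenyl]ethenyl}phenoxy)-5-methoxybenzaldehyde (stilbene E/Z)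
Conditions: K2CO3 (2 equiv), DMF, 130 °C, N2
Reagents that add atoms: none
Why: SNAr in which the ortho-formyl group activates the C–F bond towards the only nucleophile present, the ring D phenolate, and forming the A–O–D ether after the Wittig step keeps aldehyde and phosphonium salt out of the same molecule.

Step 4
Reactants: 7 2-(3-{2-[3-(benzyloxy)-4-methoxyphenyl]ethenyl}phenoxy)-5-methoxybenzaldehyde; 8 ethyl (triphenyl-λ5-phosphanylidene)acetate
Product: 9 ethyl (2E)-3-[2-(3-{2-[3-(benzyloxy)-4-methoxyphenyl]ethenyl}phenoxy)-5-methoxyphenyl]prop-2-enoate (stilbene E/Z)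
Conditions: toluene, 80 °C
Reagents that add atoms: none
Why: Wittig olefination with a stabilised ylide needs no base, is E-selective and adds the second carbon of the A–B bridge and the future ipso carbon C1 of ring B.

Step 5
Reactants: 9 ethyl (2E)-3-[2-(3-{2-[3-(benzyloxy)-4-methoxyphenyl]ethenyl}phenoxy)-5-methoxyphenyl]prop-2-enoate
Product: 10 ethyl 3-(2-{3-[2-(3-hydroxy-4-methoxyphenyl)ethyl]phenoxy}-5-methoxyphenyl)propanoate
Conditions: H2 (1–3 bar), 10% Pd/C, EtOAc–EtOH, rt
Reagents that add atoms: none
Why: Heterogeneous catalytic hydrogenation saturates both alkenes and hydrogenolyses the benzyl ether in one operation, while the diaryl ether, the methyl ethers and the ester are inert.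

Step 6
Reactants: 10 ethyl 3-(2-{3-[2-(3-hydroxy-4-methoxyphenyl)ethyl]phenoxy}-5-methoxyphenyl)propanoate
Product: 12 3-(2-{3-[2-(3-hydroxy-4-methoxyphenyl)ethyl]phenoxy}-5-methoxyphenyl)propanal, via the bis(diisobutylaluminium) phenolate/hemiacetal of 10 11 (not isolated)
Conditions: DIBAL-H (2.2 equiv), CH2Cl2, −78 °C; MeOH, then aq Rochelle salt
Reagents that add atoms: none
Why: Partial ester reduction with DIBAL-H, in which the first equivalent is consumed by the phenol and the second gives tetrahedral adduct 11, which does not collapse at −78 °C, so the aldehyde appears only on quench.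

Step 7
Reactants: 12 3-(2-{3-[2-(3-hydroxy-4-methoxyphenyl)ethyl]phenoxy}-5-methoxyphenyl)propanal
Product: 13 5-(2-{3-[2-(4,4-dibromobut-3-en-1-yl)-4-methoxyphenoxy]phenyl}ethyl)-2-methoxyphenol
Conditions: CBr4, PPh3, Zn dust (2 equiv each), CH2Cl2, rt (pre-stirred); then 12, rt
Reagents that add atoms: carbon tetrabromide, BrC(Br)(Br)Br
Why: Ramirez gem-dibromoolefination (first stage of the Corey–Fuchs sequence), run in the zinc variant, which avoids Ph3PBr2 and excess phosphine so that the free phenol is left alone, stores the alkyne in a form that the titanium reagent of step 9 does not touch.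

Step 8
Reactants: 13 5-(2-{3-[2-(4,4-dibromobut-3-en-1-yl)-4-methoxyphenoxy]phenyl}ethyl)-2-methoxyphenol; 14 acryloyl chloride
Product: 15 5-(2-{3-[2-(4,4-dibromobut-3-en-1-yl)-4-methoxyphenoxy]phenyl}ethyl)-2-methoxyphenyl prop-2-enoate
Conditions: Et3N (1.5 equiv), CH2Cl2, 0 °C, BHT (trace)
Reagents that add atoms: none
Why: O-Acylation of the only hydroxyl group by an acid chloride (nucleophilic acyl substitution) is routine for guaiacol-type phenols, and the dibromoalkene and the ethers are inert to triethylamine.

Step 9
Reactants: 15 5-(2-{3-[2-(4,4-dibromobut-3-en-1-yl)-4-methoxyphenoxy]phenyl}ethyl)-2-methoxyphenyl prop-2-enoate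
Product: 16 2-(buta-1,3-dien-2-yloxy)-4-(2-{3-[2-(4,4-dibromobut-3-en-1-yl)-4-methoxyphenoxy]phenyl}ethyl)-1-methoxybenzene
Conditions: Tebbe reagent (1.3 equiv, 0.5 M in toluene), pyridine (cat.), THF, −40 → 0 °C; aq NaOH quench; basic alumina
Reagents that add atoms: Tebbe reagent (Cp drawn η1), C[Al-]1(C)C[Ti]([Cl+]1)(C1C=CC=C1)C1C=CC=C1
Why: Tebbe methylenation ([2+2] of titanocene methylidene with the ester C=O, then cycloreversion with loss of Cp2Ti=O), established for aryl esters and for α,β-unsaturated esters, turns the acrylate into the 2-aryloxybutadiene at low temperature, and it is run while the alkyne is still a hindered trisubstituted gem-dibromoalkene because titanocene methylidene would add to a free alkyne to give a titanacyclobutene.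

Step 10
Reactants: 16 2-(buta-1,3-dien-2-yloxy)-4-(2-{3-[2-(4,4-dibromobut-3-en-1-yl)-4-methoxyphenoxy]phenyl}ethyl)-1-methoxybenzene
Product: 18 2-(buta-1,3-dien-2-yloxy)-4-(2-{3-[2-(but-3-yn-1-yl)-4-methoxyphenoxy]phenyl}ethyl)-1-methoxybenzene, via the lithium acetylide of 18 17 (not isolated)
Conditions: n-BuLi (2.05 equiv, dropwise), THF, −78 °C; then H2O, −78 °C → rt; Et3N-deactivated silica
Reagents that add atoms: none
Why: Second stage of the Corey–Fuchs alkyne synthesis, in which Br/Li exchange, loss of LiBr with 1,2-hydrogen shift (Fritsch–Buttenberg–Wiechell type) and deprotonation to acetylide 17 are all far faster at −78 °C than carbolithiation of the electron-rich dienyl ether, which has no α-hydrogen to lose, and the neutral aqueous quench spares the enol ether.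

Step 11
Reactants: 18 2-(buta-1,3-dien-2-yloxy)-4-(2-{3-[2-(but-3-yn-1-yl)-4-methoxyphenoxy]phenyl}ethyl)-1-methoxybenzene
Product: 19 di-O-methyl macrocycle with ring B as a 1-alkyl-4-aryloxycyclohexa-1,4-diene
Conditions: CoBr2(dppe) (20 mol %), Zn dust (40 mol %), ZnI2 (40 mol %), CH2Cl2, rt, argon; 18 added by syringe pump (final ca. 1 mM); filtration through basic alumina, used at once
Reagents that add atoms: none
Why: Proposed new method: zinc reduces CoBr2(dppe) and ZnI2 abstracts bromide to give a cationic cobalt(I) bisphosphine that binds the s-cis diene and the alkyne of 18, oxidative cyclisation gives an allyl-cobaltacycle, and reductive elimination releases the 1,4-cyclohexadiene with new bonds from diene C4 to the internal alkyne carbon and from diene C1 to the terminal alkyne carbon. The closest known reaction type is the intermolecular cobalt(I)-bisphosphine-catalysed neutral Diels–Alder reaction of 2-substituted 1,3-dienes (2-silyloxybutadiene included) with terminal alkynes, which has not been shown as a macrocyclisation or with 2-aryloxydienes. Ring B closes by the [4+2] itself (four diene carbons plus two alkyne carbons), and the 18-membered macrocycle closes in the same event as a type-2 intramolecular cycloaddition, the tether running from the oxygen on diene C2 to the internal alkyne carbon and ending up across C4 and C1 of the new ring. No stereocentre is formed. The step needs para over meta orientation, for which dppe on cobalt and the donor oxygen at diene C2 are the controlling elements and which the 14-atom tether is long enough not to override, the non-planar cyclohexadiene spanning its ends with less strain than a flat arene. It also needs ring closure over oligomerisation and over alkyne cyclotrimerisation, which syringe-pump addition to about 1 mM should secure, while anhydrous conditions keep both enol ethers intact towards ZnI2.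

Step 12
Reactants: 19 di-O-methyl macrocycle with ring B as a cyclohexa-1,4-diene
Product: 20 di-O-methyl ether of the target (all four rings aromatic)
Conditions: DDQ (1.1 equiv), toluene, rt
Reagents that add atoms: none
Why: Dehydrogenative aromatisation, in which hydride abstraction by DDQ from a doubly allylic CH2 of the 1,4-cyclohexadiene and proton loss are far faster than attack on the bibenzyl CH2 groups or the anisole rings, so one equivalent at rt should suffice.

Step 13
Reactants: 20 di-O-methyl ether of the target
Product: 22 target CNP0135015.0, via the bis(dibromoboryl) ether of the target 21 (not isolated)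
Conditions: BBr3 (6 equiv), CH2Cl2, −78 °C → rt; then ice–water
Reagents that add atoms: none
Why: Lewis-acid cleavage of aryl methyl ethers, in which BBr3 binds each methoxy oxygen and bromide attacks the methyl carbon (SN2), whereas the two diaryl ether bridges offer only C(sp2)–O bonds and survive.

Compound list
1 | 3-hydroxybenzyl alcohol (ring D) | OCc1cccc(O)c1 | starting material
2 | (3-hydroxybenzyl)triphenylphosphonium bromide | [Br-].Oc1cccc(c1)C[P+](c1ccccc1)(c1ccccc1)c1ccccc1 | intermediate
3 | 3-(benzyloxy)-4-methoxybenzaldehyde (ring C) | COc1ccc(C=O)cc1OCc1ccccc1 | starting material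
4 | potassium 3-[(triphenyl-λ5-phosphanylidene)methyl]phenolate (ylide, not isolated) | [K+].[O-]c1cccc(c1)C=P(c1ccccc1)(c1ccccc1)c1ccccc1 | intermediate
5 | 3-{2-[3-(benzyloxy)-4-methoxyphenyl]ethenyl}phenol (E/Z mixture, geometry left undefined because both isomers converge in step 5) | Oc1cccc(c1)C=Cc1ccc(OC)c(c1)OCc1ccccc1 | intermediate
6 | 2-fluoro-5-methoxybenzaldehyde (ring A) | COc1ccc(F)c(C=O)c1 | starting material
7 | 2-(3-{2-[3-(benzyloxy)-4-methoxyphenyl]ethenyl}phenoxy)-5-methoxybenzaldehyde (stilbene E/Z, undefined) | O=Cc1cc(OC)ccc1Oc1cccc(c1)C=Cc1ccc(OC)c(c1)OCc1ccccc1 | intermediate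
8 | ethyl (triphenyl-λ5-phosphanylidene)acetate | CCOC(=O)C=P(c1ccccc1)(c1ccccc1)c1ccccc1 | starting material
9 | ethyl (2E)-3-[2-(3-{2-[3-(benzyloxy)-4-methoxyphenyl]ethenyl}phenoxy)-5-methoxyphenyl]prop-2-enoate (stilbene E/Z, undefined) | CCOC(=O)/C=C/c1cc(OC)ccc1Oc1cccc(c1)C=Cc1ccc(OC)c(c1)OCc1ccccc1 | intermediate
10 | ethyl 3-(2-{3-[2-(3-hydroxy-4-methoxyphenyl)ethyl]phenoxy}-5-methoxyphenyl)propanoate | CCOC(=O)CCc1cc(OC)ccc1Oc1cccc(c1)CCc1ccc(OC)c(O)c1 | intermediate
11 | bis(diisobutylaluminium) phenolate/hemiacetal of 10 (racemic at the hemiacetal carbon, not isolated) | CCOC(CCc1cc(OC)ccc1Oc1cccc(c1)CCc1ccc(OC)c(c1)O[Al](CC(C)C)CC(C)C)O[Al](CC(C)C)CC(C)C | intermediate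
12 | 3-(2-{3-[2-(3-hydroxy-4-methoxyphenyl)ethyl]phenoxy}-5-methoxyphenyl)propanal | O=CCCc1cc(OC)ccc1Oc1cccc(c1)CCc1ccc(OC)c(O)c1 | intermediate
13 | 5-(2-{3-[2-(4,4-dibromobut-3-en-1-yl)-4-methoxyphenoxy]phenyl}ethyl)-2-methoxyphenol | BrC(Br)=CCCc1cc(OC)ccc1Oc1cccc(c1)CCc1ccc(OC)c(O)c1 | intermediate
14 | acryloyl chloride | C=CC(=O)Cl | starting material
15 | 5-(2-{3-[2-(4,4-dibromobut-3-en-1-yl)-4-methoxyphenoxy]phenyl}ethyl)-2-methoxyphenyl prop-2-enoate | BrC(Br)=CCCc1cc(OC)ccc1Oc1cccc(c1)CCc1ccc(OC)c(c1)OC(=O)C=C | intermediate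
16 | 2-(buta-1,3-dien-2-yloxy)-4-(2-{3-[2-(4,4-dibromobut-3-en-1-yl)-4-methoxyphenoxy]phenyl}ethyl)-1-methoxybenzene | BrC(Br)=CCCc1cc(OC)ccc1Oc1cccc(c1)CCc1ccc(OC)c(c1)OC(=C)C=C | intermediate
17 | lithium acetylide of 18 (not isolated) | [Li]C#CCCc1cc(OC)ccc1Oc1cccc(c1)CCc1ccc(OC)c(c1)OC(=C)C=C | intermediate
18 | 2-(buta-1,3-dien-2-yloxy)-4-(2-{3-[2-(but-3-yn-1-yl)-4-methoxyphenoxy]phenyl}ethyl)-1-methoxybenzene (key-step precursor) | C=CC(=C)Oc1cc(ccc1OC)CCc1cccc(c1)Oc1ccc(OC)cc1CCC#C | intermediate
19 | di-O-methyl macrocycle with ring B as a 1-alkyl-4-aryloxycyclohexa-1,4-diene (key-step product) | COc1ccc2c(c1)CCC1=CCC(=CC1)Oc1cc(ccc1OC)CCc1cccc(c1)O2 | intermediate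
20 | di-O-methyl ether of the target | COc1ccc2c(c1)CCc1ccc(cc1)Oc1cc(ccc1OC)CCc1cccc(c1)O2 | intermediate
21 | bis(dibromoboryl) ether of the target (not isolated) | BrB(Br)Oc1ccc2c(c1)CCc1ccc(cc1)Oc1cc(ccc1OB(Br)Br)CCc1cccc(c1)O2 | intermediate
22 | CNP0135015.0 (achiral macrocyclic bis(bibenzyl) diether) | Oc1ccc2c(c1)CCc1ccc(cc1)Oc1cc(ccc1O)CCc1cccc(c1)O2 | target

Total step count: 13
Longest linear sequence: 13 steps (1 → 22). Partners 3, 6, 8 and 14 are bought.

Steps most likely to fail

Step 11 (Proposed new method). Several processes could defeat it: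
- Intermolecular cycloaddition and alkyne cyclotrimerisation may outrun ring closure at the dilution at which the catalyst still turns over.
- The tether may steer the cycloaddition to the meta orientation.
- The zinc Lewis acid may degrade the dienyl ether.

The fallback uses known chemistry only. Ring B is brought in intact, and the macrocycle is closed at the A–B bridge by an intramolecular Wittig olefination. It sets out from aldehyde 7. NaBH4 in MeOH gives the ring A benzylic alcohol F1. H2 over Pd/C in EtOAc saturates the stilbene and removes the benzyl group to give the phenol alcohol F2. SNAr with 4-fluorobenzaldehyde (K2CO3, DMF, 120 °C) gives the ring B aldehyde F3. PPh3·HBr in refluxing MeCN gives the ω-formyl phosphonium bromide F4. Slow addition of this salt to NaOMe in CH2Cl2 at high dilution closes the 18-membered ring as the macrocyclic stilbene F5 (E/Z). Hydrogenation (H2, Pd/C) then comes back to the route at 20.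

Step 9. The new dienyl ether may polymerise or hydrolyse on the aluminium and titanium residues. The titanium methylidene may also engage the vinyl group instead of the carbonyl group. The fallback makes the enol ether C–O bond by cross-coupling rather than by carbonyl methylenation, and it then needs neither a titanium carbene nor an organolithium. It sets out from phenol ester 10. Methyl vinyl ketone is converted (Tf2O, 2,6-di-tert-butyl-4-methylpyridine, CH2Cl2) into buta-1,3-dien-2-yl triflate F6. This is joined to 10 by palladium-catalysed coupling of an enol triflate with a phenol (Pd2(dba)3, bulky biarylphosphine, K3PO4, toluene, 80 °C) to give the dienyl ether ester F7. DIBAL-H at −78 °C gives the dienyl ether aldehyde F8. Ohira–Bestmann homologation (dimethyl (1-diazo-2-oxopropyl)phosphonate, K2CO3, MeOH, rt) comes back to the route at 18.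

Step 10. Any excess of butyllithium may start carbolithiation and anionic oligomerisation of the diene, or may induce loss of aryloxide from the dienyl ether. The fallback replaces the organolithium chemistry by hydrogenolysis and E2 elimination. It sets out from 16. Palladium-catalysed hydrogenolysis of the less hindered C–Br bond (Pd(PPh3)4, Bu3SnH, toluene, rt) gives the (Z)-1-bromoalkene F9. Its anti-periplanar H and Br are then lost on treatment with TBAF·3H2O in DMF at 60 °C, which comes back to the route at 18.

Further compounds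
F1 | step 11 | [2-(3-{2-[3-(benzyloxy)-4-methoxyphenyl]ethenyl}phenoxy)-5-methoxyphenyl]methanol (stilbene E/Z, undefined) | OCc1cc(OC)ccc1Oc1cccc(c1)C=Cc1ccc(OC)c(c1)OCc1ccccc1
F2 | step 11 | 5-(2-{3-[2-(hydroxymethyl)-4-methoxyphenoxy]phenyl}ethyl)-2-methoxyphenol | OCc1cc(OC)ccc1Oc1cccc(c1)CCc1ccc(OC)c(O)c1
F3 | step 11 | 4-[5-(2-{3-[2-(hydroxymethyl)-4-methoxyphenoxy]phenyl}ethyl)-2-methoxyphenoxy]benzaldehyde | OCc1cc(OC)ccc1Oc1cccc(c1)CCc1ccc(OC)c(c1)Oc1ccc(C=O)cc1
F4 | step 11 | {2-[3-(2-{3-(4-formylphenoxy)-4-methoxyphenyl}ethyl)phenoxy]-5-methoxybenzyl}triphenylphosphonium bromide | [Br-].O=Cc1ccc(cc1)Oc1cc(ccc1OC)CCc1cccc(c1)Oc1ccc(OC)cc1C[P+](c1ccccc1)(c1ccccc1)c1ccccc1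
F5 | step 11 | di-O-methyl macrocycle with a CH=CH bridge between rings A and B (E/Z, undefined) | COc1ccc2c(c1)C=Cc1ccc(cc1)Oc1cc(ccc1OC)CCc1cccc(c1)O2
F6 | step 9 | buta-1,3-dien-2-yl trifluoromethanesulfonate | C=CC(=C)OS(=O)(=O)C(F)(F)F
F7 | step 9 | ethyl 3-[2-(3-{2-[3-(buta-1,3-dien-2-yloxy)-4-methoxyphenyl]ethyl}phenoxy)-5-methoxyphenyl]propanoate | C=CC(=C)Oc1cc(ccc1OC)CCc1cccc(c1)Oc1ccc(OC)cc1CCC(=O)OCC
F8 | step 9 | 3-[2-(3-{2-[3-(buta-1,3-dien-2-yloxy)-4-methoxyphenyl]ethyl}phenoxy)-5-methoxyphenyl]propanal | C=CC(=C)Oc1cc(ccc1OC)CCc1cccc(c1)Oc1ccc(OC)cc1CCC=O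
F9 | step 10 | 4-[2-(3-{2-[(3Z)-4-bromobut-3-en-1-yl]-4-methoxyphenoxy}phenyl)ethyl]-2-(buta-1,3-dien-2-yloxy)-1-methoxybenzene | C=CC(=C)Oc1cc(ccc1OC)CCc1cccc(c1)Oc1ccc(OC)cc1CC/C=C\Br
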